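## The problem

Target 15 is a single tetrahydrofuran ring (O1, C2–C5) with four contiguous stereocentres. The aryl groups at C2 and C5 are cis, the acetoxymethyl arms at C3 and C4 are cis, and each arm is trans to the aryl next to it. A mirror plane through O1 and the midpoint of C3–C4 makes the compound meso, so only relative configuration has to be controlled and racemic intermediates suffice. The hard element is the 3,4-cis pair of arms: each arm avoids its neighbouring aryl but eclipses the other arm, so equilibration of a monocyclic ester cannot be relied on to set it. Control can be passed around the ring. The C4/C5 relationship can be carried in from a small-ring precursor, C5 can direct C2 during ring closure, and C4 can direct C3 if the two arms are tied for a time in a cis-fused five-membered lactone. The catechols oxidise easily and must stay masked to the end, and the primary acetates do not survive hydride, alkoxide or hot nucleophiles, so they go on late. Both ring C–O bonds are benzylic and para-oxygenated, so they can ionise under strong acid and can be hydrogenolysed. The enabling feature is that C5 (aryl and O1) and C3 (bearing a carbon that can be at carboxyl level) stand 1,3 across C4, which is the pattern of a 2-arylcyclopropane-1,1-dicarboxylate, while O1=C2(aryl) is the carbonyl of the same aromatic aldehyde from which that cyclopropane is built.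

## Retrosynthesis

**15 ⇐ 14.** The four aryl O–benzyl bonds are cut last. Benzyl ethers survive every earlier reagent and come off under neutral hydrogenolysis, which leaves the acetates alone. Unmasking the catechols at the very end avoids carrying an oxidisable group. The forward step must cleave aryl benzyl ethers faster than the ring's benzylic C–O bonds.

**14 ⇐ 13 ⇐ 12.** The two acetyl C–O bonds are cut to give meso diol 13. Both hydroxymethyl arms of 13 are then traced to the carbonyl and the O–CH2 of the cis-fused γ-lactone 12. A lactone is preferred over a diester here because a five-membered ring fused to the tetrahydrofuran can only be cis, which fixes the 3,4-cis relationship by constraint. The forward steps are a hydride reduction and an acetylation.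

**12 ⇐ 11 ⇐ 9 (through 10).** An extra methoxycarbonyl group is added back at C3 to give lactone ester 11, and the lactone C–O bond is opened to the silyl ether diester 9 (free alcohol 10 in between). This makes C3 a non-stereogenic malonate carbon, so the ring-forming step has one stereocentre fewer to control. Forward, the C4 arm can only lactonise onto the ester on its own face, and loss of the other ester must leave the ring fusion cis.

**9 ⇐ 8 + 1.** The key cut removes C5–O1 and C2–C3 together, giving donor–acceptor cyclopropane 8 and aldehyde 1. Cutting C3–C4 (radical or oxidative coupling) or both exocyclic C–C bonds was weighed against this. The chosen cut forms the ring, both aryl-bearing stereocentres and two bonds in one step, and both fragments come from the same aldehyde. The forward reaction must open the cyclopropane with inversion at the benzylic carbon (cis in 8 becomes 4,5-trans in 9) and close with 2,5-cis selectivity.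

**8 ⇐ 5 + 7; 7 ⇐ 6.** The two cyclopropane bonds to the malonate carbon are cut, giving Z-alkene 5 and diazomalonate 7, which comes from malonate 6 by diazo transfer. Carbene transfer is stereospecific, so the cis relationship in 8 reduces to alkene geometry. The forward step needs an intermolecular cyclopropanation of a 1,2-disubstituted alkene by a malonate carbenoid, which is the least routine of the supporting steps.

**5 ⇐ 4 ⇐ 3 ⇐ 1 + 2.** The silyl ether is removed (4), the allylic alcohol is traced to Z-enoate 3, and the C=C bond is cut to aldehyde 1 and phosphonate 2. A Z-selective olefination of an aromatic aldehyde is reliable, and 1 already carries the protected catechol.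

## Roads not taken

**Alternative 1:** Biomimetic β–β dimerisation with water capture. The cut is C3–C4 together with both ring C–O bonds. Forward, one-electron oxidation (Ag2O in wet acetone) of the mono-benzylated caffeyl acetate A1 would couple two β-carbons to a bis-quinone methide; water adds at one benzylic carbon and the new hydroxyl closes onto the other to give A2, and hydrogenolysis would then give 15.
- Merits: it is by far the shortest road, uses the symmetry of the target fully and needs one protecting group per ring.
- Weak points: phenoxyl radical coupling of such monomers favours β–5 and β–O–4 products over β–β. The β–β coupling itself gives both diastereomers of the bis-quinone methide, so 3,4-cis and 3,4-trans products form together. Intermolecular water addition and the closing etherification are not stereocontrolled at C2 and C5.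
- Comparison: on step count this road is clearly better. The chosen plan sets against it that each of the four relative configurations has an assigned control element and that the meso isomer is not fished out of a mixture.

**Alternative 2:** Syn bis-methoxycarbonylation of a dihydrofuran. The cut is the two exocyclic C–C bonds at C3 and C4. Forward, PdCl2 with CuCl2 under CO in methanol would add two ester groups syn across the C3=C4 bond of cis-2,5-diaryl-2,5-dihydrofuran A3, on the face away from the aryls, to give diester A4; reduction would reach 13.
- Merits: syn addition guarantees the 3,4-cis relationship and the two aryls select the face, so the stereochemical argument at C3/C4 is cleaner than in the chosen plan.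
- Weak points: A3 is a doubly benzylic, doubly allylic ether that aromatises easily to the furan under oxidising palladium conditions. After the first C–Pd bond forms, β-hydride elimination toward C2 or C5 competes with CO insertion. Hindered internal alkenes are poor substrates for this dicarbonylation. A3 must also be made as the pure cis isomer first.
- Comparison: if the carbonylation worked it would be shorter and stereochemically more transparent. The chosen plan sets against it that its key reaction type is established on closely related substrates and that it carries no oxidation-prone dihydrofuran.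

**Alternative 3:** Iodine-transfer radical cyclisation. The cut is C3–C4, with the C2 aryl added later. Forward, Et3B with air would convert iodoacetal A5 to the C3 radical, which closes 5-exo onto the vinyl group and picks up iodine to give A6; acetate displacement of the iodide, arylation of the acetal carbon through an oxocarbenium ion and debenzylation would follow.
- Merits: 5-exo cyclisations of haloacetal radicals are among the most dependable five-ring closures, they run under neutral conditions, and the C5 aryl should favour the 4,5-trans relationship.
- Weak points: the 3,4-cis preference of such closures is usually modest. After the key step only one aryl is in place and C2 is still an acetal, so a second stereoselective C–C bond formation and a displacement at a hindered primary iodide remain. The acetal epimers complicate handling. The route ignores the symmetry of the target.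
- Comparison: as a single bond-forming event the radical closure is probably more reliable than the annulation chosen here, and the step count is similar. The chosen plan sets against it that ring, both aryl-bearing centres and two bonds arrive together, and that C3 is fixed by a lactone constraint and not by a kinetic preference.

Key step: step 6

Remark on the chemistry: the target is the achiral meso isomer (2,5-cis, 3,4-cis, 2,3-trans), so all chiral intermediates are prepared and used as racemates; their SMILES show one enantiomer.

## Steps

Step 1
Reactants: 1 3,4-bis(benzyloxy)benzaldehyde; 2 methyl bis(2,2,2-trifluoroethyl)phosphonoacetate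
Product: 3 methyl (Z)-3-[3,4-bis(benzyloxy)phenyl]prop-2-enoate
Conditions: 2, KN(SiMe3)2, 18-crown-6, THF, −78 °C; then 1
Reagents that add atoms: none
Why: Still–Gennari olefination; the electron-poor trifluoroethyl phosphonate makes elimination from the kinetic syn adduct fast, which should give the Z-enoate with aromatic aldehydes.

Step 2
Reactants: 3 methyl (Z)-3-[3,4-bis(benzyloxy)phenyl]prop-2-enoate
Product: 4 (Z)-3-[3,4-bis(benzyloxy)phenyl]prop-2-en-1-ol
Conditions: i-Bu2AlH (2.5 equiv), CH2Cl2, −78 °C; aq. potassium sodium tartrate
Reagents that add atoms: none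
Why: 1,2-reduction of an enoate with i-Bu2AlH at low temperature should leave the Z double bond and the benzyl ethers untouched.

Step 3
Reactants: 4 (Z)-3-[3,4-bis(benzyloxy)phenyl]prop-2-en-1-ol
Product: 5 (Z)-{[3-(3,4-bis(benzyloxy)phenyl)prop-2-en-1-yl]oxy}(tert-butyl)diphenylsilane
Conditions: TBDPSCl, imidazole, DMF, 0 °C → rt
Reagents that add atoms: tert-butyl(chloro)diphenylsilane, CC(C)(C)[Si](Cl)(c1ccccc1)c1ccccc1
Why: Standard silylation of a primary alcohol; the bulky, Lewis-acid-stable TBDPS ether should suppress oxonium ylide formation in step 5 and survive step 6.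

Step 4
Reactants: 6 dimethyl malonate
Product: 7 dimethyl 2-diazomalonate
Conditions: 4-acetamidobenzenesulfonyl azide, Et3N, MeCN, 0 °C → rt
Reagents that add atoms: 4-acetamidobenzenesulfonyl azide, CC(=O)Nc1ccc(cc1)S(=O)(=O)N=[N+]=[N-]
Why: Regitz diazo transfer to an active methylene compound, a routine preparation of diazomalonates.

Step 5
Reactants: 5 (Z)-{[3-(3,4-bis(benzyloxy)phenyl)prop-2-en-1-yl]oxy}(tert-butyl)diphenylsilane; 7 dimethyl 2-diazomalonate
Product: 8 dimethyl 2-[3,4-bis(benzyloxy)phenyl]-3-{[(tert-butyldiphenylsilyl)oxy]methyl}cyclopropane-1,1-dicarboxylate (aryl and silyloxymethyl cis)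
Conditions: 7 (1.5 equiv, slow addition), Rh2(esp)2 (1 mol %; esp = α,α,α′,α′-tetramethyl-1,3-benzenedipropanoate), CH2Cl2, 0 °C → rt
Reagents that add atoms: none
Why: Rhodium carbenoid cyclopropanation; the carbene adds to the electron-rich styrenyl double bond in one stereospecific event, so the Z geometry of 5 should become the cis relationship of aryl and silyloxymethyl in 8. The chelating dicarboxylate catalyst is the one best suited to malonate carbenoids.

Step 6
Reactants: 8 dimethyl 2-[3,4-bis(benzyloxy)phenyl]-3-{[(tert-butyldiphenylsilyl)oxy]methyl}cyclopropane-1,1-dicarboxylate (aryl and silyloxymethyl cis); 1 3,4-bis(benzyloxy)benzaldehyde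
Product: 9 dimethyl 2,5-bis[3,4-bis(benzyloxy)phenyl]-4-{[(tert-butyldiphenylsilyl)oxy]methyl}tetrahydrofuran-3,3-dicarboxylate (2,5-cis; 4,5-trans)
Conditions: 1 (3 equiv), Sn(OTf)2 (10 mol %), CH2Cl2, −20 °C → rt
Reagents that add atoms: none
Why: Divalent tin triflate chelates the geminal diester of 8 and polarises the bond between the malonate carbon and the benzylic carbon; the carbonyl oxygen of 1 attacks the benzylic carbon from the side opposite the departing malonate (SN2-like, intimate ion pair) and forms C5–O1 with inversion. The resulting oxocarbenium–malonate zwitterion closes C2–C3 in a formally 5-(enolexo)-endo-trig aldol-type addition, which is accessible because the electrophile is a cation tethered through its own oxygen. The closest known reaction type is the Lewis-acid-catalysed [3+2] annulation of 2-arylcyclopropane-1,1-diesters with aldehydes to 2,5-cis tetrahydrofurans, which has also been run on 3-substituted cyclopropanes (there with AlCl3, the first variation to try if Sn(OTf)2 is slow). C5 is set by the stereospecific inversion: aryl and silyloxymethyl are cis in 8, so they become 4,5-trans in 9, C4 itself being untouched. C2 is set in the closure: an E-oxocarbenium ion in an envelope with both aryl groups pseudo-equatorial gives 2,5-cis, and the C4 arm is pseudo-equatorial in the same envelope, so nothing opposes it. The step needs capture by the aldehyde to outrun ionisation of the cyclopropane; a mild Lewis acid at low temperature, an excess of the nucleophilic electron-rich aldehyde and the robust TBDPS and benzyl ethers are meant to secure this.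

Step 7
Reactants: 9 dimethyl 2,5-bis[3,4-bis(benzyloxy)phenyl]-4-{[(tert-butyldiphenylsilyl)oxy]methyl}tetrahydrofuran-3,3-dicarboxylate (2,5-cis; 4,5-trans)
Product: 11 methyl 4,6-bis[3,4-bis(benzyloxy)phenyl]-1-oxotetrahydro-1H,3H-furo[3,4-c]furan-6a-carboxylate (cis-fused; aryls cis to each other and trans to the lactone ring), via hydroxymethyl diester 10 (not isolated)
Conditions: Bu4NF, THF, 0 °C → rt
Reagents that add atoms: none
Why: Fluoride desilylation frees the alkoxide of 10, which can reach only the ester on its own face and closes a cis-fused γ-lactone by intramolecular transesterification. No existing stereocentre changes; C3 becomes stereogenic with its remaining ester trans to the C4 arm.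

Step 8
Reactants: 11 methyl 4,6-bis[3,4-bis(benzyloxy)phenyl]-1-oxotetrahydro-1H,3H-furo[3,4-c]furan-6a-carboxylate (cis-fused)
Product: 12 4,6-bis[3,4-bis(benzyloxy)phenyl]tetrahydro-1H,3H-furo[3,4-c]furan-1-one (cis-fused; aryls cis to each other and trans to the lactone ring)
Conditions: LiCl, H2O, DMSO, 150 °C
Reagents that add atoms: none
Why: Krapcho dealkoxycarbonylation; chloride demethylates the angular ester, the carboxylate loses CO2 and the lactone enolate is protonated. Only the cis-fused bicyclo[3.3.0] lactone is viable, so the new C3–H must end up cis to the C4–H, which places the C3 carbonyl cis to the C4 methylene and trans to the C2 aryl.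

Step 9
Reactants: 12 4,6-bis[3,4-bis(benzyloxy)phenyl]tetrahydro-1H,3H-furo[3,4-c]furan-1-one (cis-fused)
Product: 13 meso-{(2R,3S,4R,5S)-2,5-bis[3,4-bis(benzyloxy)phenyl]tetrahydrofuran-3,4-diyl}dimethanol
Conditions: LiAlH4, THF, 0 °C → rt
Reagents that add atoms: none
Why: Hydride reduction of a lactone to the 1,4-diol; aryl benzyl ethers and the ring are inert, and no stereocentre is touched, so the cis arms are kept.

Step 10
Reactants: 13 meso-{(2R,3S,4R,5S)-2,5-bis[3,4-bis(benzyloxy)phenyl]tetrahydrofuran-3,4-diyl}dimethanol
Product: 14 meso-{(2R,3S,4R,5S)-2,5-bis[3,4-bis(benzyloxy)phenyl]tetrahydrofuran-3,4-diyl}bis(methylene) diacetate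
Conditions: Ac2O, pyridine, DMAP (cat.), CH2Cl2, 0 °C → rt
Reagents that add atoms: acetic anhydride, CC(=O)OC(C)=O
Why: DMAP-catalysed acetylation of two primary alcohols; the phenols are still benzylated, so only the aliphatic acetates can form.

Step 11
Reactants: 14 meso-{(2R,3S,4R,5S)-2,5-bis[3,4-bis(benzyloxy)phenyl]tetrahydrofuran-3,4-diyl}bis(methylene) diacetate
Product: 15 meso-[(2R,3S,4R,5S)-2,5-bis(3,4-dihydroxyphenyl)tetrahydrofuran-3,4-diyl]bis(methylene) diacetate
Conditions: H2 (1 atm), 10% Pd/C, EtOAc, rt, exclusion of air on work-up
Reagents that add atoms: none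
Why: Hydrogenolysis of aryl benzyl ethers under neutral conditions leaves the acetates alone. Aryl O–benzyl bonds cleave much faster than the ring's dialkyl benzylic C–O bonds, so a short exposure in a non-acidic solvent should spare C2–O1 and C5–O1.

## Compound list

1 | 3,4-bis(benzyloxy)benzaldehyde | O=Cc1ccc(OCc2ccccc2)c(OCc2ccccc2)c1 | starting material
2 | methyl bis(2,2,2-trifluoroethyl)phosphonoacetate | COC(=O)CP(=O)(OCC(F)(F)F)OCC(F)(F)F | starting material
3 | methyl (Z)-3-[3,4-bis(benzyloxy)phenyl]prop-2-enoate | COC(=O)/C=C\c1ccc(OCc2ccccc2)c(OCc2ccccc2)c1 | intermediate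
4 | (Z)-3-[3,4-bis(benzyloxy)phenyl]prop-2-en-1-ol | OC/C=C\c1ccc(OCc2ccccc2)c(OCc2ccccc2)c1 | intermediate
5 | (Z)-{[3-(3,4-bis(benzyloxy)phenyl)prop-2-en-1-yl]oxy}(tert-butyl)diphenylsilane | CC(C)(C)[Si](c1ccccc1)(c1ccccc1)OC/C=C\c1ccc(OCc2ccccc2)c(OCc2ccccc2)c1 | intermediate
6 | dimethyl malonate | COC(=O)CC(=O)OC | starting material
7 | dimethyl 2-diazomalonate | COC(=O)C(=[N+]=[N-])C(=O)OC | intermediate
8 | dimethyl 2-[3,4-bis(benzyloxy)phenyl]-3-{[(tert-butyldiphenylsilyl)oxy]methyl}cyclopropane-1,1-dicarboxylate, aryl and silyloxymethyl cis (racemic) | COC(=O)C1(C(=O)OC)[C@H](c2ccc(OCc3ccccc3)c(OCc3ccccc3)c2)[C@@H]1CO[Si](c1ccccc1)(c1ccccc1)C(C)(C)C | intermediate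
9 | dimethyl 2,5-bis[3,4-bis(benzyloxy)phenyl]-4-{[(tert-butyldiphenylsilyl)oxy]methyl}tetrahydrofuran-3,3-dicarboxylate, 2,5-cis and 4,5-trans (racemic) | CC(C)(C)[Si](c1ccccc1)(c1ccccc1)OC[C@@H]1C(C(=O)OC)(C(=O)OC)[C@@H](c2ccc(OCc3ccccc3)c(OCc3ccccc3)c2)O[C@H]1c1ccc(OCc2ccccc2)c(OCc2ccccc2)c1 | intermediate
10 | dimethyl 2,5-bis[3,4-bis(benzyloxy)phenyl]-4-(hydroxymethyl)tetrahydrofuran-3,3-dicarboxylate, 2,5-cis and 4,5-trans (racemic) | OC[C@@H]1C(C(=O)OC)(C(=O)OC)[C@@H](c2ccc(OCc3ccccc3)c(OCc3ccccc3)c2)O[C@H]1c1ccc(OCc2ccccc2)c(OCc2ccccc2)c1 | intermediate (not isolated)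
11 | methyl 4,6-bis[3,4-bis(benzyloxy)phenyl]-1-oxotetrahydro-1H,3H-furo[3,4-c]furan-6a-carboxylate, cis-fused, aryls cis to each other and trans to the lactone ring (racemic); in tetrahydrofuran numbering C3 carries the ester and the lactone carbonyl, C4 the lactone CH2 | O=C1OC[C@@H]2[C@@]1(C(=O)OC)[C@@H](c1ccc(OCc3ccccc3)c(OCc3ccccc3)c1)O[C@H]2c1ccc(OCc2ccccc2)c(OCc2ccccc2)c1 | intermediate
12 | 4,6-bis[3,4-bis(benzyloxy)phenyl]tetrahydro-1H,3H-furo[3,4-c]furan-1-one, cis-fused, aryls cis to each other and trans to the lactone ring (racemic) | O=C1OC[C@@H]2[C@H]1[C@@H](c1ccc(OCc3ccccc3)c(OCc3ccccc3)c1)O[C@H]2c1ccc(OCc2ccccc2)c(OCc2ccccc2)c1 | intermediate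
13 | meso-{(2R,3S,4R,5S)-2,5-bis[3,4-bis(benzyloxy)phenyl]tetrahydrofuran-3,4-diyl}dimethanol | OC[C@@H]1[C@H](CO)[C@@H](c2ccc(OCc3ccccc3)c(OCc3ccccc3)c2)O[C@H]1c1ccc(OCc2ccccc2)c(OCc2ccccc2)c1 | intermediate
14 | meso-{(2R,3S,4R,5S)-2,5-bis[3,4-bis(benzyloxy)phenyl]tetrahydrofuran-3,4-diyl}bis(methylene) diacetate | CC(=O)OC[C@@H]1[C@H](COC(C)=O)[C@@H](c2ccc(OCc3ccccc3)c(OCc3ccccc3)c2)O[C@H]1c1ccc(OCc2ccccc2)c(OCc2ccccc2)c1 | intermediate
15 | meso-[(2R,3S,4R,5S)-2,5-bis(3,4-dihydroxyphenyl)tetrahydrofuran-3,4-diyl]bis(methylene) diacetate | CC(=O)OC[C@@H]1[C@H](COC(C)=O)[C@@H](c2ccc(O)c(O)c2)O[C@H]1c1ccc(O)c(O)c1 | target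

Total step count: 11. Longest linear sequence: 10 steps (1, 2, 3, 5, 6, 7, 8, 9, 10, 11); step 4 is a one-step side branch.

## Least certain steps

**Step 6 (key step).** The most likely failure is loss of stereochemical fidelity before capture. The 4-benzyloxy group stabilises a benzylic cation and the cis-cyclopropane is strained, so Lewis-acid ionisation with cis-to-trans isomerisation of the cyclopropane can compete with the SN2-like attack of the weakly nucleophilic aldehyde, and the 4,5-cis series would then leak in. Slow turnover of the 3-substituted cyclopropane is the second concern.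

The fallback separates the two bond formations. It sets out from 8 and 1 and returns at 9. Part of 1 is reduced with NaBH4 to [3,4-bis(benzyloxy)phenyl]methanol F1. Compound 8 is opened with F1 under mild catalysis (Cu(OTf)2 or Yb(OTf)3, CH2Cl2, 0 °C). An alcohol is a far better nucleophile than an aldehyde, and this ring opening of 2-arylcyclopropane-1,1-diesters proceeds at the benzylic carbon with inversion. It gives dimethyl 2-{1-[3,4-bis(benzyloxy)phenyl]-1-{[3,4-bis(benzyloxy)benzyl]oxy}-3-[(tert-butyldiphenylsilyl)oxy]propan-2-yl}malonate F2. Oxidation of the dialkoxybenzyl ether CH2 of F2 with DDQ (CH2Cl2, 4 Å molecular sieves, catalytic Cu(OTf)2 to enolise the malonate) would generate the same oxocarbenium ion as in step 6, and the tethered malonate would trap it to give 9. The open points of this fallback are hydride abstraction at the wrong benzylic position and over-oxidation of 9.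

**Step 5.** Malonate carbenoids are sluggish toward 1,2-disubstituted alkenes. Carbene dimerisation, attack on the electron-rich arene or ylide formation at the ether oxygen may outpace cyclopropanation of the hindered Z-alkene.

The fallback delivers the carbene intramolecularly. It sets out from 4 and returns at 11. Alcohol 4 is acylated with methyl malonyl chloride (pyridine, CH2Cl2) to methyl (Z)-3-[3,4-bis(benzyloxy)phenyl]prop-2-en-1-yl malonate F3. Diazo transfer as in step 4 gives the diazomalonate F4. Rh2(OAc)4 in CH2Cl2 then closes methyl 6-[3,4-bis(benzyloxy)phenyl]-2-oxo-3-oxabicyclo[3.1.0]hexane-1-carboxylate F5, in which the tether enforces the cis relationship of aryl and CH2O. F5 is itself a donor–acceptor cyclopropane and would be annulated with 1 under the conditions of step 6 to give 11 directly, bypassing 5, 8, 9 and 10. A lactone–ester acceptor has much less precedent in this annulation than a diester, which is why this shorter path is held in reserve.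

**Step 8.** At 150 °C the lactone enolate has the ring oxygen β to it at C2, so retro-oxa-Michael opening of the tetrahydrofuran is possible, as is chloride attack at the lactone CH2.

The fallback avoids a free enolate. It sets out from 11 and returns at 12. Selective cleavage of the methyl ester with Me3SnOH (1,2-dichloroethane, 80 °C) gives 4,6-bis[3,4-bis(benzyloxy)phenyl]-1-oxotetrahydro-1H,3H-furo[3,4-c]furan-6a-carboxylic acid F6. Heating F6 in toluene decarboxylates it through the cyclic transition state of a malonic half-acid to the neutral enol, which tautomerises to the cis-fused lactone 12.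

**Step 11.** Over-reduction is the risk: once a para-hydroxyl is unmasked, the ring C2–O1 and C5–O1 bonds are more easily hydrogenolysed, and the free catechols oxidise in air during work-up.

The fallback replaces hydrogenolysis by Lewis-acid debenzylation. It sets out from 14 and returns at 15. BCl3 with pentamethylbenzene as cation scavenger (CH2Cl2, −78 °C) removes aryl benzyl ethers without hydrogen and tolerates acetates; the temperature must stay low to avoid ionising the ring ether. No new compound is made on the way.

## Further compounds

F1 | step 6 | [3,4-bis(benzyloxy)phenyl]methanol | OCc1ccc(OCc2ccccc2)c(OCc2ccccc2)c1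
F2 | step 6 | dimethyl 2-{1-[3,4-bis(benzyloxy)phenyl]-1-{[3,4-bis(benzyloxy)benzyl]oxy}-3-[(tert-butyldiphenylsilyl)oxy]propan-2-yl}malonate (relative configuration from inversion at the benzylic carbon of 8; racemic) | CC(C)(C)[Si](c1ccccc1)(c1ccccc1)OC[C@@H]([C@@H](OCc1ccc(OCc2ccccc2)c(OCc2ccccc2)c1)c1ccc(OCc2ccccc2)c(OCc2ccccc2)c1)C(C(=O)OC)C(=O)OC
F3 | step 5 | methyl (Z)-3-[3,4-bis(benzyloxy)phenyl]prop-2-en-1-yl malonate | COC(=O)CC(=O)OC/C=C\c1ccc(OCc2ccccc2)c(OCc2ccccc2)c1
F4 | step 5 | methyl (Z)-3-[3,4-bis(benzyloxy)phenyl]prop-2-en-1-yl 2-diazomalonate | COC(=O)C(=[N+]=[N-])C(=O)OC/C=C\c1ccc(OCc2ccccc2)c(OCc2ccccc2)c1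
F5 | step 5 | methyl 6-[3,4-bis(benzyloxy)phenyl]-2-oxo-3-oxabicyclo[3.1.0]hexane-1-carboxylate, aryl cis to the lactone CH2 (racemic) | COC(=O)[C@]12C(=O)OC[C@H]1[C@H]2c1ccc(OCc2ccccc2)c(OCc2ccccc2)c1
F6 | step 8 | 4,6-bis[3,4-bis(benzyloxy)phenyl]-1-oxotetrahydro-1H,3H-furo[3,4-c]furan-6a-carboxylic acid, cis-fused (racemic) | O=C1OC[C@@H]2[C@@]1(C(=O)O)[C@@H](c1ccc(OCc3ccccc3)c(OCc3ccccc3)c1)O[C@H]2c1ccc(OCc2ccccc2)c(OCc2ccccc2)c1
F0 | step 11 | none | none
A1 | alternative 1 | (E)-3-[3-(benzyloxy)-4-hydroxyphenyl]prop-2-en-1-yl acetate | CC(=O)OC/C=C/c1ccc(O)c(OCc2ccccc2)c1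
A2 | alternative 1 | meso-{2,5-bis[3-(benzyloxy)-4-hydroxyphenyl]tetrahydrofuran-3,4-diyl}bis(methylene) diacetate (2,5-cis, 3,4-cis, 2,3-trans) | CC(=O)OC[C@@H]1[C@H](COC(C)=O)[C@@H](c2ccc(O)c(OCc3ccccc3)c2)O[C@H]1c1ccc(O)c(OCc2ccccc2)c1
A3 | alternative 2 | cis-2,5-bis[3,4-bis(benzyloxy)phenyl]-2,5-dihydrofuran (meso) | C1=C[C@H](c2ccc(OCc3ccccc3)c(OCc3ccccc3)c2)O[C@@H]1c1ccc(OCc2ccccc2)c(OCc2ccccc2)c1
A4 | alternative 2 | meso-dimethyl 2,5-bis[3,4-bis(benzyloxy)phenyl]tetrahydrofuran-3,4-dicarboxylate (2,3-trans, 3,4-cis, 4,5-trans) | COC(=O)[C@@H]1[C@H](C(=O)OC)[C@@H](c2ccc(OCc3ccccc3)c(OCc3ccccc3)c2)O[C@H]1c1ccc(OCc2ccccc2)c(OCc2ccccc2)c1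
A5 | alternative 3 | 3-({1-[3,4-bis(benzyloxy)phenyl]prop-2-en-1-yl}oxy)-3-ethoxy-2-iodopropyl acetate (racemic; mixture at the acetal and iodide carbons) | C=C[C@H](c1ccc(OCc2ccccc2)c(OCc2ccccc2)c1)OC(OCC)C(I)COC(C)=O
A6 | alternative 3 | {5-[3,4-bis(benzyloxy)phenyl]-2-ethoxy-4-(iodomethyl)tetrahydrofuran-3-yl}methyl acetate, 3,4-cis and 4,5-trans (racemic; acetal epimers) | IC[C@@H]1[C@H](COC(C)=O)C(OCC)O[C@H]1c1ccc(OCc2ccccc2)c(OCc2ccccc2)c1
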